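## Retrosynthetic overview
1. The target is the ring-A cyclo-isomer of the acyclic all-E geranylgeranyl α-linolenate. Disconnect C10–C15 (geranylgeranyl numbering), which reverses a protonation-type terpene cyclase step: H+ adds to C14, C10 attacks C15, and the C11 cation loses H-12.
2. The acyclic ester is cut at the acyl C–O bond into geranylgeraniol and α-linolenic acid. The fatty ester goes on first and also switches off the 2,3-olefin.
3. The only stereocentre (C10, S) is set during ring closure by a chiral proton. The proton source is the SnCl4 complex of an (R)-BINOL mono(2-fluorobenzyl) ether, made in one step from (R)-BINOL.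
4. Ring order: there is one ring (ring A), formed in the last step together with the stereocentre.

Assumption: bulk annatto-derived (2E,6E,10E)-geranylgeraniol counts as cheap and commercial, and the (R)-ligand gives the same ring-A sense here (10S) as with other polyprenoids; if the antipode forms, (S)-BINOL is used instead.

## Route

Step 1
Reactants: 1 (2E,6E,10E)-geranylgeraniol; 2 α-linolenic acid
Product: 4 (2E,6E,10E)-geranylgeranyl (9Z,12Z,15Z)-octadeca-9,12,15-trienoate, via O-acylisourea 3 (not isolated)
Conditions: DCC (1.1 equiv), 4-(dimethylamino)pyridine (0.1 equiv), CH2Cl2, 0 °C to rt, Ar, dark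
Reagents that add atoms: none
Why: Steglich esterification, in which DCC turns 2 into O-acylisourea 3 and 4-(dimethylamino)pyridine relays the acyl group to the primary allylic alcohol under neutral conditions, so there is no allylic transposition, no E/Z leakage, no conjugation of the skipped Z-triene, and no stereocentre is made.

Step 2
Reactants: 5 (R)-1,1'-bi-2-naphthol; 6 2-fluorobenzyl bromide
Product: 7 (R)-2'-[(2-fluorobenzyl)oxy]-1,1'-binaphthalen-2-ol
Conditions: K2CO3 (1.1 equiv), 6 (1.0 equiv), acetone, reflux, 16 h
Reagents that add atoms: none
Why: Williamson ether synthesis, in which the hydrogen-bond-stabilised mono-phenoxide of 5 is alkylated once and the remaining, more hindered and less acidic OH reacts much more slowly, while the binaphthyl axis keeps its R configuration because its rotation barrier is far above what refluxing acetone supplies.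

Step 3
Reactants: 4 (2E,6E,10E)-geranylgeranyl α-linolenate; 7 (R)-BINOL mono(2-fluorobenzyl) ether (chiral proton carrier, not incorporated, recovered)
Product: 9 (2E,6E)-3,7-dimethyl-9-[(1S)-2,6,6-trimethylcyclohex-2-en-1-yl]nona-2,6-dien-1-yl (9Z,12Z,15Z)-octadeca-9,12,15-trienoate, via tertiary C11 cation 8 (not isolated)
Conditions: 7 (2.2 equiv), SnCl4 (2.0 equiv, 1 M in CH2Cl2), toluene (0.02 M), −78 °C, 48–72 h, stopped near 70% conversion; Et3N then aq. NaHCO3 at −78 °C; AgNO3–silica, then reversed-phase HPLC; recovered 4 recycled
Reagents that add atoms: none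
Why: Proposed new method: the phenolic O–H of 7, acidified by chelation to SnCl4, is a bulky chiral proton that reaches only the unhindered terminal isopropylidene; it protonates C14 on one enantiotopic face while C10 closes onto C15 through a chair-like transition state, which sets C10 as S (the ring-A sense that R-configured BINOL mono-ether acids of this kind give with polyprenoids), and cation 8, held in toluene at −78 °C as a contact ion pair with the basic aryloxystannate, loses the axial H-12 aligned with its empty p orbital (H-10 is shielded by the gem-dimethyl group and the side chain) faster than the unfolded chain brings C6=C7 into bonding distance, while any exocyclic olefin is re-protonated to 8 and drained to the same endocyclic olefin without touching C10, the 2,3-olefin is switched off by the SnCl4-bound acyloxy group (allylic esters survive even superacid at this temperature) and the Z-disubstituted olefins of the acyl chain could only give secondary cations; the closest known reaction type is the Yamamoto-type enantioselective polyene cyclisation with Lewis acid-assisted chiral Brønsted acids, in which ring-A-only olefins are known to accumulate and need a second, stronger achiral acid to cyclise further.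

## Compound list
1 | (2E,6E,10E)-geranylgeraniol | OC/C=C(\C)CC/C=C(\C)CC/C=C(\C)CCC=C(C)C | starting material
2 | α-linolenic acid, (9Z,12Z,15Z)-octadeca-9,12,15-trienoic acid | CC/C=C\C/C=C\C/C=C\CCCCCCCC(=O)O | starting material
3 | O-(α-linolenoyl)-N,N'-dicyclohexylisourea | CC/C=C\C/C=C\C/C=C\CCCCCCCC(=O)OC(=NC1CCCCC1)NC1CCCCC1 | intermediate
4 | (2E,6E,10E)-geranylgeranyl α-linolenate | CC/C=C\C/C=C\C/C=C\CCCCCCCC(=O)OC/C=C(\C)CC/C=C(\C)CC/C=C(\C)CCC=C(C)C | intermediate
5 | (R)-1,1'-bi-2-naphthol (R axis; SMILES cannot encode the axis) | Oc1ccc2ccccc2c1-c1c(O)ccc2ccccc12 | starting material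
6 | 2-fluorobenzyl bromide | Fc1ccccc1CBr | starting material
7 | (R)-2'-[(2-fluorobenzyl)oxy]-1,1'-binaphthalen-2-ol (R axis; SMILES cannot encode the axis) | Oc1ccc2ccccc2c1-c1c(OCc2ccccc2F)ccc2ccccc12 | intermediate
8 | monocyclic tertiary cation: ring A closed, positive charge on C11, C10 configured as in 9 | CC/C=C\C/C=C\C/C=C\CCCCCCCC(=O)OC/C=C(\C)CC/C=C(\C)CC[C@@H]1[C+](C)CCCC1(C)C | intermediate
9 | (2E,6E)-3,7-dimethyl-9-[(1S)-2,6,6-trimethylcyclohex-2-en-1-yl]nona-2,6-dien-1-yl α-linolenate (CNP0115076.1) | CC/C=C\C/C=C\C/C=C\CCCCCCCC(=O)OC/C=C(\C)CC/C=C(\C)CC[C@@H]1C(C)=CCCC1(C)C | target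

## Step count and risks
Total step count: 3 (two from 1 to 9, one for the chiral controller).
Longest linear sequence: 2 steps (1 → 4 → 9). The branch 5 → 7 → 9 is equally long.

**Most likely to fail: step 3.**
- The least certain point is how cation 8 partitions between proton loss and capture by C6=C7. Capture would give bicyclic labdane-type and then tricyclic esters.
- Proton loss may also give the exocyclic olefin, or the tetrasubstituted olefin, which erases C10.
- The ester may tie up SnCl4 and erode selectivity.
- A realistic outcome is 25–40% of 9 per pass at about 80–90% ee. The last few percent of the antipode must then be removed by preparative SFC on a chiral phase.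

Fallback for step 3: move the same asymmetric ring closure to a truncated chain that cannot cyclise further, then add the missing C5 unit. It sets out from ligand 7 and comes back to the route at 9. Commercial (2E,6E)-farnesyl bromide and PhSO2Na in DMF give (2E,6E)-farnesyl phenyl sulfone F1. Treating F1 with 7/SnCl4 in toluene at −78 °C gives (S)-α-monocyclofarnesyl phenyl sulfone F2. The only remaining olefin in F1 is allylic to the sulfonyl group and too poor a nucleophile to attack the cation, so the cascade must stop at ring A. As an aryl sulfone, F2 may also allow the ee to be raised by crystallisation. Deprotonation with t-BuOK in THF/DMF at −40 °C and alkylation with (E)-4-bromo-3-methylbut-2-enyl acetate, the retinoid C5 building block, gives the C20 5-phenylsulfonyl acetate F3 as a C5 epimer mixture of no consequence. Excess LiBHEt3 at −78 °C first removes the acetate to give the C20 5-phenylsulfonyl alcohol F4, which is not isolated. Adding PdCl2(dppp) (5 mol%) at 0 °C then replaces the allylic sulfonyl group by hydride at C5, with the 6E olefin kept in place, to give the monocyclic alcohol F5. Esterifying F5 with 2 (DCC, 4-(dimethylamino)pyridine, CH2Cl2) gives 9.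

**Second: step 2.** Bis-alkylation and unreacted 5 can lower the yield of 7, and traces of 5 would act as a competing, less selective acid in step 3.

Fallback for step 2: it sets out from 5 and comes back at 7, replacing phenoxide alkylation by a redox condensation. This is a Mitsunobu etherification with 2-fluorobenzyl alcohol, PPh3 and DIAD in THF at 0 °C to rt. On this diol it stops at the mono-ether because the second OH is too hindered to attack the alkoxyphosphonium ion. It makes no new compound F0.

**Third: step 1.** The risk is low. It consists of rearrangement of 3 to the N-acylurea and autoxidation of the triene.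

Fallback for step 1: it sets out from 1 and comes back at 4, forming the ester bond at the allylic carbon instead of the acyl carbon. PBr3 in Et2O at −10 °C converts 1 into (2E,6E,10E)-geranylgeranyl bromide F6. Caesium α-linolenate F7, made from 2 and Cs2CO3 in DMF, displaces the bromide by SN2 at rt to give 4.

## Further compounds
F1 | step 3 | (2E,6E)-farnesyl phenyl sulfone | O=S(=O)(c1ccccc1)C/C=C(\C)CC/C=C(\C)CCC=C(C)C
F2 | step 3 | (S)-α-monocyclofarnesyl phenyl sulfone, (E)-3-methyl-5-[(1S)-2,6,6-trimethylcyclohex-2-en-1-yl]pent-2-en-1-yl phenyl sulfone | O=S(=O)(c1ccccc1)C/C=C(\C)CC[C@@H]1C(C)=CCCC1(C)C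
F3 | step 3 | (2E,6E)-3,7-dimethyl-5-(phenylsulfonyl)-9-[(1S)-2,6,6-trimethylcyclohex-2-en-1-yl]nona-2,6-dien-1-yl acetate (C5 epimers) | CC(=O)OC/C=C(\C)CC(/C=C(\C)CC[C@@H]1C(C)=CCCC1(C)C)S(=O)(=O)c1ccccc1
F4 | step 3 | (2E,6E)-3,7-dimethyl-5-(phenylsulfonyl)-9-[(1S)-2,6,6-trimethylcyclohex-2-en-1-yl]nona-2,6-dien-1-ol (C5 epimers) | OC/C=C(\C)CC(/C=C(\C)CC[C@@H]1C(C)=CCCC1(C)C)S(=O)(=O)c1ccccc1
F5 | step 3 | (2E,6E)-3,7-dimethyl-9-[(1S)-2,6,6-trimethylcyclohex-2-en-1-yl]nona-2,6-dien-1-ol | OC/C=C(\C)CC/C=C(\C)CC[C@@H]1C(C)=CCCC1(C)C
F0 | step 2 | none | none
F6 | step 1 | (2E,6E,10E)-geranylgeranyl bromide | BrC/C=C(\C)CC/C=C(\C)CC/C=C(\C)CCC=C(C)C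
F7 | step 1 | caesium α-linolenate | CC/C=C\C/C=C\C/C=C\CCCCCCCC(=O)[O-].[Cs+]
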